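**Plan**
- Retrosynthesis: the four MOM ethers are removed last. The C2–C3 bond of the pyranone ring is then cut as a retro-Petasis–Ferrier step to a 4-methylidene-1,3-benzodioxine, whose C=CH2 goes back to the C=O of a 1,3-benzodioxin-4-one. The two acetal C–O bonds are then cut to an A-ring salicylic acid and a B-ring aldehyde.
- Enabling feature: in the pyran-4-one ring, O1 and the C4 carbonyl are 1,3-related across C2–C3, and C2 is a benzylic carbon between O1 and the 2',4'-dioxygenated B ring. C2 can therefore be carried as an acetal carbon that ionises to an oxocarbenium ion, with C3/C4 as an enol.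
- A ring: methyl 2,4,6-trihydroxybenzoate is C-prenylated, bis-MOM protected at O4/O6 and saponified. B ring: 2,4-dihydroxybenzaldehyde is O-prenylated, MOM protected, rearranged (aromatic Claisen, giving the 1,1-dimethylallyl group) and MOM protected again.
- Ring order: the 1,3-dioxin-4-one ring is made first by acetalisation, its carbonyl is methylenated, and the skeleton is then rearranged to the chroman-4-one.
- Stereochemistry: the only stereocentre (C2, S) is set in the rearrangement by a chiral Brønsted acid, enantioconvergently from the racemic acetal.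

Key step: step 10

Assumption: the sense of induction of the chiral acid cannot be predicted with certainty; the catalyst enantiomer is chosen to deliver 14. Compounds 11 and 12 use 1,3-benzodioxine numbering (O1, C2, O3, C4); compounds 14–16 use flavanone numbering.

**Route**

Step 1
Reactants: 1 methyl 2,4,6-trihydroxybenzoate
Product: 2 methyl 2,4,6-trihydroxy-3-(3-methylbut-2-en-1-yl)benzoate
Conditions: prenyl bromide (1.0 equiv), DBU, THF, 0 °C → rt
Reagents that add atoms: prenyl bromide, CC(C)=CCBr
Why: Base-mediated Friedel–Crafts-type C-prenylation of the phloroglucinol nucleus, whose phenoxide reacts at carbon with the soft allylic bromide; C3 and C5 of 1 are equivalent, so only one mono-C-prenyl constitution can form, and one equivalent of bromide limits over-alkylation.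

Step 2
Reactants: 2 methyl 2,4,6-trihydroxy-3-(3-methylbut-2-en-1-yl)benzoate
Product: 3 methyl 2-hydroxy-4,6-bis(methoxymethoxy)-3-(3-methylbut-2-en-1-yl)benzoate
Conditions: MOMCl (2.1 equiv), i-Pr2NEt, CH2Cl2, 0 °C
Reagents that add atoms: chloromethyl methyl ether, COCCl
Why: Williamson-type MOM etherification should take the most acidic para 4-OH and the less hindered ortho 6-OH, while the 2-OH, flanked by the prenyl group and chelated to the ester carbonyl, should stay free and so reserve the oxygen next to the prenyl group for the later ring O1 (site assignment to be confirmed by NOE/HMBC).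

Step 3
Reactants: 3 methyl 2-hydroxy-4,6-bis(methoxymethoxy)-3-(3-methylbut-2-en-1-yl)benzoate
Product: 4 2-hydroxy-4,6-bis(methoxymethoxy)-3-(3-methylbut-2-en-1-yl)benzoic acid
Conditions: KOH, MeOH/H2O, 70 °C; then 1 M HCl to pH 4, 0 °C
Reagents that add atoms: none
Why: Saponification of the hindered salicylate, to which the MOM ethers and the prenyl group are stable, with a cold and only mildly acidic work-up to avoid decarboxylation of the electron-rich salicylic acid and loss of MOM.

Step 4
Reactants: 5 2,4-dihydroxybenzaldehyde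
Product: 6 2-hydroxy-4-[(3-methylbut-2-en-1-yl)oxy]benzaldehyde
Conditions: prenyl bromide, K2CO3, acetone, reflux
Reagents that add atoms: prenyl bromide, CC(C)=CCBr
Why: Williamson ether synthesis that is selective for the more acidic, non-chelated 4-OH, the 2-OH being hydrogen-bonded to the aldehyde.

Step 5
Reactants: 6 2-hydroxy-4-[(3-methylbut-2-en-1-yl)oxy]benzaldehyde
Product: 7 2-(methoxymethoxy)-4-[(3-methylbut-2-en-1-yl)oxy]benzaldehyde
Conditions: MOMCl, i-Pr2NEt, CH2Cl2, 0 °C → rt
Reagents that add atoms: chloromethyl methyl ether, COCCl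
Why: MOM etherification of the remaining phenol removes the chelate that would otherwise steer the later rearrangement towards C3.

Step 6
Reactants: 7 2-(methoxymethoxy)-4-[(3-methylbut-2-en-1-yl)oxy]benzaldehyde
Product: 8 4-hydroxy-2-(methoxymethoxy)-5-(2-methylbut-3-en-2-yl)benzaldehyde
Conditions: PhNEt2, 190–200 °C, sealed tube
Reagents that add atoms: none
Why: Aromatic Claisen [3,3]-sigmatropic rearrangement of the aryl prenyl ether, followed by tautomerisation, delivers the 1,1-dimethylallyl group to the ortho position C5 and not to C3, which lies between two oxygen substituents and is too hindered to take a quaternary carbon.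

Step 7
Reactants: 8 4-hydroxy-2-(methoxymethoxy)-5-(2-methylbut-3-en-2-yl)benzaldehyde
Product: 9 2,4-bis(methoxymethoxy)-5-(2-methylbut-3-en-2-yl)benzaldehyde
Conditions: NaH, MOMCl, DMF, 0 °C
Reagents that add atoms: chloromethyl methyl ether, COCCl
Why: Williamson-type MOM protection of the hindered phenol through its sodium phenoxide; the aldehyde has no α-hydrogen and tolerates NaH.

Step 8
Reactants: 4 2-hydroxy-4,6-bis(methoxymethoxy)-3-(3-methylbut-2-en-1-yl)benzoic acid, 9 2,4-bis(methoxymethoxy)-5-(2-methylbut-3-en-2-yl)benzaldehyde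
Product: 11 2-[2,4-bis(methoxymethoxy)-5-(2-methylbut-3-en-2-yl)phenyl]-5,7-bis(methoxymethoxy)-8-(3-methylbut-2-en-1-yl)-4H-1,3-benzodioxin-4-one (racemic), via bis(trimethylsilyl) derivative 10 (not isolated)
Conditions: HMDS, CH2Cl2, rt, then evaporation; 9, TMSOTf (10 mol %), CH2Cl2, −78 → −40 °C; pyridine quench
Reagents that add atoms: hexamethyldisilazane, C[Si](C)(C)N[Si](C)(C)C (its Me3Si groups stand in 10 only)
Why: TMSOTf-catalysed Noyori-type silyl acetalisation of the aldehyde with the bis-silylated hydroxy acid, as in the first stage of a Petasis–Ferrier union, closes the 1,3-dioxin-4-one on the only free phenol oxygen (the one next to the prenyl group); the acetal centre forms as a racemate, which does not matter here.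

Step 9
Reactants: 11 2-[2,4-bis(methoxymethoxy)-5-(2-methylbut-3-en-2-yl)phenyl]-5,7-bis(methoxymethoxy)-8-(3-methylbut-2-en-1-yl)-4H-1,3-benzodioxin-4-one (racemic)
Product: 12 2-[2,4-bis(methoxymethoxy)-5-(2-methylbut-3-en-2-yl)phenyl]-5,7-bis(methoxymethoxy)-4-methylidene-8-(3-methylbut-2-en-1-yl)-4H-1,3-benzodioxine (racemic)
Conditions: Cp2TiMe2 (3 equiv), toluene/THF, 65 °C, dark; filtration through basic alumina
Reagents that add atoms: dimethyltitanocene, C[Ti](C)(C1C=CC=C1)C1C=CC=C1
Why: Petasis methylenation (titanocene methylidene, [2+2]/retro-[2+2] through an oxatitanacyclobutane) converts the lactone-type carbonyl into the exocyclic enol ether under non-acidic, non-basic conditions that leave the acetal, the MOM ethers and both alkenes intact.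

Step 10
Reactants: 12 2-[2,4-bis(methoxymethoxy)-5-(2-methylbut-3-en-2-yl)phenyl]-5,7-bis(methoxymethoxy)-4-methylidene-8-(3-methylbut-2-en-1-yl)-4H-1,3-benzodioxine (racemic)
Product: 14 (2S)-2-[2,4-bis(methoxymethoxy)-5-(2-methylbut-3-en-2-yl)phenyl]-5,7-bis(methoxymethoxy)-8-(3-methylbut-2-en-1-yl)-2,3-dihydro-4H-chromen-4-one, via oxocarbenium enol ion pair 13 (not isolated)
Conditions: 3,3'-bis(2,4,6-triisopropylphenyl)-BINOL N-triflylphosphoramide (5 mol %, whichever enantiomer leads to the 2S flavanone), 4 Å MS, toluene, −40 → −20 °C; Et3N quench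
Reagents that add atoms: none
Why: Proposed new method: the chiral acid protonates the enol-acetal unit of 12 and the C2–O3 bond ionises (directly after O-protonation, or by fragmentation after C-protonation and re-enolisation), because the O-aryl oxocarbenium ion is strongly stabilised by the 2,4-dioxygenated aryl group on C2; this gives ion pair 13, in which the tethered aryl-ketone enol is hydrogen-bonded to the chiral anion, and the enol carbon then adds to the oxocarbenium carbon with return of the proton to the catalyst, a net [1,3] O-to-C shift that turns the 1,3-benzodioxine into the chroman-4-one. The closest known reaction types are the Lewis-acid-promoted Petasis–Ferrier rearrangement of 4-methylidene-1,3-dioxanes to tetrahydropyran-4-ones and the chiral phosphoric acid-catalysed aza-Petasis–Ferrier rearrangement of hemiaminal vinyl ethers. The pyranone ring closes in the 6-(enolendo)-endo-trig mode. The acetal centre of racemic 12 is erased in 13, so both enantiomers pass through one achiral cation and the new C2 centre is set only by the chiral counter-anion, which shields one face of the E-oxocarbenium ion while it holds the enol (enantioconvergent, 2S expected with the catalyst enantiomer chosen). The step needs the enol to win over the 8-prenyl alkene (Prins-type closure on the same cation) and the benzylic acetal to ionise in preference to the MOM acetals; the much higher nucleophilicity of the enol and the much greater stability of the aryl- and oxygen-stabilised cation should secure both, and molecular sieves suppress hydrolysis.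

Step 11
Reactants: 14 (2S)-2-[2,4-bis(methoxymethoxy)-5-(2-methylbut-3-en-2-yl)phenyl]-5,7-bis(methoxymethoxy)-8-(3-methylbut-2-en-1-yl)-2,3-dihydro-4H-chromen-4-one
Product: 16 (2S)-2-[2,4-dihydroxy-5-(2-methylbut-3-en-2-yl)phenyl]-5,7-dihydroxy-8-(3-methylbut-2-en-1-yl)-2,3-dihydro-4H-chromen-4-one (AChE-IN-17), via tetrakis(trimethylsilyl) ether 15 (not isolated)
Conditions: TMSOTf, 2,2'-bipyridyl, MeCN, 0 °C → rt; then H2O
Reagents that add atoms: trimethylsilyl trifluoromethanesulfonate, C[Si](C)(C)OS(=O)(=O)C(F)(F)F (its Me3Si groups stand in 15 only)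
Why: TMSOTf/2,2'-bipyridyl converts aromatic MOM ethers into aryl TMS ethers that water hydrolyses, so all four phenols are freed under buffered, non-basic conditions at or below room temperature that should neither open the flavanone ring (C2 stays S) nor cyclise the prenyl group onto the 7-OH.

**Compound list**
1 | methyl 2,4,6-trihydroxybenzoate | COC(=O)c1c(O)cc(O)cc1O | starting material
2 | methyl 2,4,6-trihydroxy-3-(3-methylbut-2-en-1-yl)benzoate | COC(=O)c1c(O)cc(O)c(CC=C(C)C)c1O | intermediate
3 | methyl 2-hydroxy-4,6-bis(methoxymethoxy)-3-(3-methylbut-2-en-1-yl)benzoate | COC(=O)c1c(OCOC)cc(OCOC)c(CC=C(C)C)c1O | intermediate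
4 | 2-hydroxy-4,6-bis(methoxymethoxy)-3-(3-methylbut-2-en-1-yl)benzoic acid | OC(=O)c1c(OCOC)cc(OCOC)c(CC=C(C)C)c1O | intermediate
5 | 2,4-dihydroxybenzaldehyde | O=Cc1ccc(O)cc1O | starting material
6 | 2-hydroxy-4-[(3-methylbut-2-en-1-yl)oxy]benzaldehyde | O=Cc1ccc(OCC=C(C)C)cc1O | intermediate
7 | 2-(methoxymethoxy)-4-[(3-methylbut-2-en-1-yl)oxy]benzaldehyde | O=Cc1ccc(OCC=C(C)C)cc1OCOC | intermediate
8 | 4-hydroxy-2-(methoxymethoxy)-5-(2-methylbut-3-en-2-yl)benzaldehyde | O=Cc1cc(C(C)(C)C=C)c(O)cc1OCOC | intermediate
9 | 2,4-bis(methoxymethoxy)-5-(2-methylbut-3-en-2-yl)benzaldehyde | O=Cc1cc(C(C)(C)C=C)c(OCOC)cc1OCOC | intermediate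
10 | trimethylsilyl 4,6-bis(methoxymethoxy)-3-(3-methylbut-2-en-1-yl)-2-(trimethylsilyloxy)benzoate (not isolated) | C[Si](C)(C)OC(=O)c1c(OCOC)cc(OCOC)c(CC=C(C)C)c1O[Si](C)(C)C | intermediate
11 | 2-[2,4-bis(methoxymethoxy)-5-(2-methylbut-3-en-2-yl)phenyl]-5,7-bis(methoxymethoxy)-8-(3-methylbut-2-en-1-yl)-4H-1,3-benzodioxin-4-one (racemic) | O=C1OC(c2cc(C(C)(C)C=C)c(OCOC)cc2OCOC)Oc2c(CC=C(C)C)c(OCOC)cc(OCOC)c21 | intermediate
12 | 2-[2,4-bis(methoxymethoxy)-5-(2-methylbut-3-en-2-yl)phenyl]-5,7-bis(methoxymethoxy)-4-methylidene-8-(3-methylbut-2-en-1-yl)-4H-1,3-benzodioxine (racemic) | C=C1OC(c2cc(C(C)(C)C=C)c(OCOC)cc2OCOC)Oc2c(CC=C(C)C)c(OCOC)cc(OCOC)c21 | intermediate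
13 | {[2,4-bis(methoxymethoxy)-5-(2-methylbut-3-en-2-yl)phenyl]methylidene}[2-(1-hydroxyethenyl)-3,5-bis(methoxymethoxy)-6-(3-methylbut-2-en-1-yl)phenyl]oxonium, cation of the ion pair with the catalyst anion (not isolated) | C=C(O)c1c(OCOC)cc(OCOC)c(CC=C(C)C)c1[O+]=Cc1cc(C(C)(C)C=C)c(OCOC)cc1OCOC | intermediate
14 | (2S)-2-[2,4-bis(methoxymethoxy)-5-(2-methylbut-3-en-2-yl)phenyl]-5,7-bis(methoxymethoxy)-8-(3-methylbut-2-en-1-yl)-2,3-dihydro-4H-chromen-4-one | C=CC(C)(C)c1cc([C@@H]2CC(=O)c3c(OCOC)cc(OCOC)c(CC=C(C)C)c3O2)c(OCOC)cc1OCOC | intermediate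
15 | (2S)-2-[5-(2-methylbut-3-en-2-yl)-2,4-bis(trimethylsilyloxy)phenyl]-8-(3-methylbut-2-en-1-yl)-5,7-bis(trimethylsilyloxy)-2,3-dihydro-4H-chromen-4-one (not isolated) | C=CC(C)(C)c1cc([C@@H]2CC(=O)c3c(O[Si](C)(C)C)cc(O[Si](C)(C)C)c(CC=C(C)C)c3O2)c(O[Si](C)(C)C)cc1O[Si](C)(C)C | intermediate
16 | (2S)-2-[2,4-dihydroxy-5-(2-methylbut-3-en-2-yl)phenyl]-5,7-dihydroxy-8-(3-methylbut-2-en-1-yl)-2,3-dihydro-4H-chromen-4-one (AChE-IN-17) | C=CC(C)(C)c1cc([C@@H]2CC(=O)c3c(O)cc(O)c(CC=C(C)C)c3O2)c(O)cc1O | target

Total step count: 11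
Longest linear sequence: 8 steps (steps 4–7, then 8–11)

**Steps most likely to fail**

1. Step 10 (Proposed new method). The chiral anion may discriminate poorly between the faces of the oxocarbenium ion, an uncatalysed or product-racemising background pathway may erode the enantiomeric purity, or the acid may trigger ionisation elsewhere in the molecule. Fallback (known chemistry, racemic rearrangement followed by kinetic resolution): it sets out from 12 and comes back to the route at 14. Compound 12 is rearranged under the classical Lewis-acid Petasis–Ferrier conditions (Me2AlCl, CH2Cl2, −78 °C) to racemic 2-[2,4-bis(methoxymethoxy)-5-(2-methylbut-3-en-2-yl)phenyl]-5,7-bis(methoxymethoxy)-8-(3-methylbut-2-en-1-yl)-2,3-dihydro-4H-chromen-4-one (F1). The racemic ketone F1 is then submitted to asymmetric transfer hydrogenation under kinetic-resolution conditions (Rh or Ru TsDPEN catalyst, HCO2H/Et3N, EtOAc, rt, run to about half conversion). The catalyst enantiomer is chosen so that the (2R)-ketone is reduced faster, to the cis-alcohol (2R,4R)-2-[2,4-bis(methoxymethoxy)-5-(2-methylbut-3-en-2-yl)phenyl]-5,7-bis(methoxymethoxy)-8-(3-methylbut-2-en-1-yl)-3,4-dihydro-2H-chromen-4-ol (F2). The alcohol F2 is removed by chromatography; the ketone that is left is the (2S)-enantiomer 14, at which the route is rejoined.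

2. Step 9. Methylenation of the electron-rich carbonyl, flanked by the 5-OMOM group, may be sluggish, and the enol acetal may hydrolyse during isolation. Fallback (chalcone route, which avoids the enol acetal altogether): it sets out from acid 4 and comes back to the route at 14. Acid 4 with excess MeLi (THF, 0 °C, then aqueous work-up) should give 1-[2-hydroxy-4,6-bis(methoxymethoxy)-3-(3-methylbut-2-en-1-yl)phenyl]ethan-1-one (F3). Claisen–Schmidt condensation of the methyl ketone F3 with aldehyde 9 (KOH, EtOH/H2O, rt) should give (E)-3-[2,4-bis(methoxymethoxy)-5-(2-methylbut-3-en-2-yl)phenyl]-1-[2-hydroxy-4,6-bis(methoxymethoxy)-3-(3-methylbut-2-en-1-yl)phenyl]prop-2-en-1-one (F4). Intramolecular oxa-Michael cyclisation of the chalcone F4 (NaOAc, EtOH, reflux) through its only free phenol, the one next to the prenyl group, should give the racemic flavanone F1. F1 is then resolved by the transfer-hydrogenation kinetic resolution described under point 1, which removes the (2R)-enantiomer as the alcohol F2 and leaves 14.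

3. Step 2. Site selection between the two chelated ortho-hydroxyl groups may be incomplete or reversed; protection of the 2-OH instead of the 6-OH would lead into the 6-prenyl series. Fallback (protection before prenylation, so that the prenyl group is placed by the free phenol): it sets out from 1 and comes back to the route at 3. Compound 1 is bis-protected first (MOMCl, i-Pr2NEt, CH2Cl2) to methyl 2-hydroxy-4,6-bis(methoxymethoxy)benzoate (F5); the two ortho-hydroxyl groups of 1 are equivalent, so no site selection is needed. The sodium phenoxide of F5 (NaH, toluene) is then C-alkylated with prenyl bromide at its only free ortho carbon, as is usual for phenoxide ion pairs in non-polar solvents, which should give 3.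

**Further compounds**
F1 | step 10 | 2-[2,4-bis(methoxymethoxy)-5-(2-methylbut-3-en-2-yl)phenyl]-5,7-bis(methoxymethoxy)-8-(3-methylbut-2-en-1-yl)-2,3-dihydro-4H-chromen-4-one (racemic) | C=CC(C)(C)c1cc(C2CC(=O)c3c(OCOC)cc(OCOC)c(CC=C(C)C)c3O2)c(OCOC)cc1OCOC
F2 | step 10 | (2R,4R)-2-[2,4-bis(methoxymethoxy)-5-(2-methylbut-3-en-2-yl)phenyl]-5,7-bis(methoxymethoxy)-8-(3-methylbut-2-en-1-yl)-3,4-dihydro-2H-chromen-4-ol | C=CC(C)(C)c1cc([C@H]2C[C@@H](O)c3c(OCOC)cc(OCOC)c(CC=C(C)C)c3O2)c(OCOC)cc1OCOC
F3 | step 9 | 1-[2-hydroxy-4,6-bis(methoxymethoxy)-3-(3-methylbut-2-en-1-yl)phenyl]ethan-1-one | CC(=O)c1c(OCOC)cc(OCOC)c(CC=C(C)C)c1O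
F4 | step 9 | (E)-3-[2,4-bis(methoxymethoxy)-5-(2-methylbut-3-en-2-yl)phenyl]-1-[2-hydroxy-4,6-bis(methoxymethoxy)-3-(3-methylbut-2-en-1-yl)phenyl]prop-2-en-1-one | O=C(/C=C/c1cc(C(C)(C)C=C)c(OCOC)cc1OCOC)c1c(OCOC)cc(OCOC)c(CC=C(C)C)c1O
F5 | step 2 | methyl 2-hydroxy-4,6-bis(methoxymethoxy)benzoate | COC(=O)c1c(OCOC)cc(OCOC)cc1O
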